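**Retrosynthetic overview**

1. Feature: the benzene ring of the chromene (C4a, C5, C6, C7, C8, C8a) is fully substituted, with oxygen on C5, C7 and C8a alternating with carbon on C4a, C6 and C8; a 3-alkoxycyclobutenone and a siloxyalkyne deliver exactly this pattern in one thermal benzannulation.
2. Late disconnections: O-dealkylation (C7 ethyl ether, pyrone benzyl ether), the C6–acyl bond (Friedel–Crafts), the C5 silyl ether, and O1–C2 of the pyran ring (oxidative closure of the C4a prenyl group onto the C8a hydroxyl).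
3. Key disconnection: C8a–C4a and C5–C6 (C8a–C8 is re-formed by electrocyclisation), back to a 3-ethoxy-4-(pyronylmethyl)cyclobutenone and a prenyl-substituted triisopropylsiloxyalkyne.
4. The cyclobutenone comes from a ketene–ethoxyacetylene [2+2] on a 3-(pyron-3-yl)propanoic acid, whose β-carbon is the future bridge CH2; the acid comes from Michael addition of 6-ethyl-4-hydroxy-5-methylpyran-2-one (pentan-3-one plus malonyl dichloride) to tert-butyl acrylate; the siloxyalkyne comes from ethyl 4-methylpent-3-enoate by ynolate homologation.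
5. Ring order: pyrone ring (step 2), cyclobutenone (step 6, sacrificial), benzene ring (step 8), pyran ring of the chromene (step 9).

Key step: step 8

Remark: the target has no stereocentre, so the cyclobutenone is made and used as the racemate; the pyrone hydroxyl is carried as a benzyl ether and the side-chain acid as a tert-butyl ester, so that no step needs aqueous base and the last step needs no hard demethylation.

**Route**

Step 1
Reactants: 1 pentan-3-one
Product: 2 (Z)-trimethyl(pent-2-en-3-yloxy)silane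
Conditions: TMSOTf, Et3N, CH2Cl2, 0 °C
Reagents that add atoms: trimethylsilyl trifluoromethanesulfonate, C[Si](C)(C)OS(=O)(=O)C(F)(F)F
Why: Soft enolisation with O-silylation (silyl enol ether formation) of a symmetrical ketone can give only one regioisomer, expected mainly as the Z isomer; any E isomer reacts the same way in step 2, where the double-bond geometry is lost.

Step 2
Reactants: 2 (Z)-trimethyl(pent-2-en-3-yloxy)silane; 3 malonyl dichloride
Product: 4 6-ethyl-4-hydroxy-5-methyl-2H-pyran-2-one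
Conditions: Et2O, −78 °C to rt; aqueous work-up
Reagents that add atoms: none
Why: C-acylation of the silyl enol ether by one acyl chloride of 3, then O-acylation of the enolised ketone by the second (acylation–lactonisation of an enol ether with malonyl dichloride), should close the pyrone ring, which tautomerises to the 4-hydroxy-2-pyrone.

Step 3
Reactants: 4 6-ethyl-4-hydroxy-5-methyl-2H-pyran-2-one; 5 tert-butyl acrylate
Product: 6 tert-butyl 3-(6-ethyl-4-hydroxy-5-methyl-2-oxo-2H-pyran-3-yl)propanoate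
Conditions: 5 (1.5 equiv), DBU (cat.), MeCN, 60 °C
Reagents that add atoms: none
Why: Michael addition of the vinylogous acid through its nucleophilic C3 (any O-adduct should revert under the basic conditions), and the tert-butyl ester is too hindered to lactonise onto the C4 hydroxyl.

Step 4
Reactants: 6 tert-butyl 3-(6-ethyl-4-hydroxy-5-methyl-2-oxo-2H-pyran-3-yl)propanoate
Product: 7 tert-butyl 3-[4-(benzyloxy)-6-ethyl-5-methyl-2-oxo-2H-pyran-3-yl]propanoate
Conditions: BnBr, K2CO3, acetone, 56 °C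
Reagents that add atoms: benzyl bromide, BrCc1ccccc1
Why: Williamson O-alkylation of the pyrone enolate; with C3 now substituted, alkylation at the C4 oxygen to the 4-alkoxy-2-pyrone is the expected course.

Step 5
Reactants: 7 tert-butyl 3-[4-(benzyloxy)-6-ethyl-5-methyl-2-oxo-2H-pyran-3-yl]propanoate
Product: 8 3-[4-(benzyloxy)-6-ethyl-5-methyl-2-oxo-2H-pyran-3-yl]propanoic acid
Conditions: TFA, CH2Cl2, rt
Reagents that add atoms: none
Why: Acidolysis of the tert-butyl ester (loss of 2-methylpropene) frees the acid without base, so the lactone and the benzyl vinylogous ester should not be touched.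

Step 6
Reactants: 8 3-[4-(benzyloxy)-6-ethyl-5-methyl-2-oxo-2H-pyran-3-yl]propanoic acid; 9 ethoxyacetylene
Product: 12 4-{[4-(benzyloxy)-6-ethyl-5-methyl-2-oxo-2H-pyran-3-yl]methyl}-3-ethoxycyclobut-2-en-1-one (racemic), via acid chloride 10 (not isolated), via ketene 11 (not isolated)
Conditions: (COCl)2, DMF (cat.), CH2Cl2, 0 °C to rt; concentrate; then 9 (3 equiv), Et3N, CH2Cl2, 0 °C to rt, slow addition of 10
Reagents that add atoms: none
Why: Dehydrochlorination of acid chloride 10 gives monoalkylketene 11, which is trapped in a ketene–alkoxyalkyne [2+2] cycloaddition in which the nucleophilic terminal carbon of 9 bonds to the ketene carbonyl carbon, placing ethoxy on C3 and the pyronylmethyl group on C4; the C4 stereocentre forms as the racemate and needs no control because step 8 destroys it.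

Step 7
Reactants: 13 ethyl 4-methylpent-3-enoate; 14 dibromomethane
Product: 16 triisopropyl[(5-methylhex-4-en-1-yn-1-yl)oxy]silane, via lithium ynolate 15 (not isolated)
Conditions: 14, LiTMP (2.2 equiv), THF, −78 °C, then 13; n-BuLi, −78 °C to rt; TIPSCl, −78 to 0 °C
Reagents that add atoms: chlorotriisopropylsilane, CC(C)[Si](Cl)(C(C)C)C(C)C
Why: Kowalski ester homologation: addition of LiCHBr2 (from 14) to the ester, bromine–lithium exchange and 1,2-shift of the 3-methylbut-2-enyl group should give ynolate 15, which the bulky silyl chloride traps on oxygen.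

Step 8
Reactants: 12 4-{[4-(benzyloxy)-6-ethyl-5-methyl-2-oxo-2H-pyran-3-yl]methyl}-3-ethoxycyclobut-2-en-1-one (racemic); 16 triisopropyl[(5-methylhex-4-en-1-yn-1-yl)oxy]silane
Product: 21 4-(benzyloxy)-3-{6-ethoxy-2-hydroxy-3-(3-methylbut-2-en-1-yl)-4-[(triisopropylsilyl)oxy]benzyl}-6-ethyl-5-methyl-2H-pyran-2-one, via vinylketene 17 (not isolated), via alkenylcyclobutenone 18 (not isolated), via dienylketene 19 (not isolated), via cyclohexadienone 20 (not isolated)
Conditions: 16 (1.3 equiv), toluene (0.1 M), 80 °C, then 110 °C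
Reagents that add atoms: none
Why: Proposed new method: heating should open the strained ring of 12 by 4π conrotatory electrocyclic opening (pyronylmethyl group turning outward) to vinylketene 17, whose ketene C=C takes up siloxyalkyne 16 in a [2+2] cycloaddition to 18; a second 4π opening gives dienylketene 19, which closes by thermal 6π electrocyclisation to dienone 20 and tautomerises to phenol 21. The closest known reaction is the Danheiser benzannulation of alkyl- and aryl-substituted cyclobutenones with trialkylsiloxyalkynes; a 3-alkoxy-4-alkylcyclobutenone has not been used, but its ethoxy group sits on the vinyl arm and not on the ketene carbons, so it should not blunt the cycloaddition, and alkoxy-substituted cyclobutenones are known to ring-open thermally in this temperature range. The only ring closed is the benzene ring, by 6π electrocyclisation of the dienylketene that re-forms C8a–C8, a closure that is polarity-matched because the enol ether makes C8 nucleophilic toward the ketene carbon. No stereocentre survives: the one in 12 and the transient ones in 18 and 20 are erased on aromatisation. The step needs a single orientation of alkyne uptake; the oxygen lone pair of 16 makes the prenyl-bearing carbon nucleophilic toward the ketene carbonyl carbon, so C8a–C4a and C5–C6 form and the prenyl group lands ortho and the silyloxy group meta to the new hydroxyl. An excess of 16 and moderate dilution should keep 17 from dimerising or acylating the phenol as it forms.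

Step 9
Reactants: 21 4-(benzyloxy)-3-{6-ethoxy-2-hydroxy-3-(3-methylbut-2-en-1-yl)-4-[(triisopropylsilyl)oxy]benzyl}-6-ethyl-5-methyl-2H-pyran-2-one
Product: 22 4-(benzyloxy)-3-({7-ethoxy-2,2-dimethyl-5-[(triisopropylsilyl)oxy]-2H-chromen-8-yl}methyl)-6-ethyl-5-methyl-2H-pyran-2-one
Conditions: DDQ (1.1 equiv), benzene, 80 °C
Reagents that add atoms: none
Why: DDQ should abstract hydride from the benzylic and allylic CH2 of the prenyl group, and the resulting o-quinone methide closes by oxa-6π electrocyclisation onto the C8a oxygen, the only free hydroxyl (oxidative cyclisation of an o-prenylphenol to a 2,2-dimethyl-2H-chromene).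

Step 10
Reactants: 22 4-(benzyloxy)-3-({7-ethoxy-2,2-dimethyl-5-[(triisopropylsilyl)oxy]-2H-chromen-8-yl}methyl)-6-ethyl-5-methyl-2H-pyran-2-one
Product: 23 4-(benzyloxy)-3-[(7-ethoxy-5-hydroxy-2,2-dimethyl-2H-chromen-8-yl)methyl]-6-ethyl-5-methyl-2H-pyran-2-one
Conditions: TBAF, AcOH, THF, 0 °C
Reagents that add atoms: none
Why: Fluoride-mediated cleavage of the aryl silyl ether, buffered with acetic acid so that the pyrone lactone does not meet basic fluoride.

Step 11
Reactants: 23 4-(benzyloxy)-3-[(7-ethoxy-5-hydroxy-2,2-dimethyl-2H-chromen-8-yl)methyl]-6-ethyl-5-methyl-2H-pyran-2-one; 24 2-methylpropanoyl chloride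
Product: 25 4-(benzyloxy)-3-{[7-ethoxy-5-hydroxy-2,2-dimethyl-6-(2-methylpropanoyl)-2H-chromen-8-yl]methyl}-6-ethyl-5-methyl-2H-pyran-2-one
Conditions: 24, TiCl4, CH2Cl2, −78 to −20 °C
Reagents that add atoms: none
Why: Friedel–Crafts acylation at C6, the only unsubstituted ring carbon, which is ortho to the free C5 hydroxyl and the C7 ethoxy group and para to the ring oxygen; delivery through the titanium phenoxide at low temperature should spare the chromene double bond.

Step 12
Reactants: 25 4-(benzyloxy)-3-{[7-ethoxy-5-hydroxy-2,2-dimethyl-6-(2-methylpropanoyl)-2H-chromen-8-yl]methyl}-6-ethyl-5-methyl-2H-pyran-2-one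
Product: 26 3-{[5,7-dihydroxy-2,2-dimethyl-6-(2-methylpropanoyl)-2H-chromen-8-yl]methyl}-6-ethyl-4-hydroxy-5-methyl-2H-pyran-2-one
Conditions: BCl3 (5 equiv), n-Bu4NI (3 equiv), CH2Cl2, −78 to 0 °C; MeOH, then aqueous work-up
Reagents that add atoms: none
Why: Lewis acid–iodide ether cleavage: BCl3 activates the ether oxygens and iodide removes the primary ethyl and benzyl groups by SN2 attack, which does not depend on carbonyl chelation (the ketone is already held by the C5 oxygen–boron chelate), and the low temperature should leave the chromene intact.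

**Compound list**

1 | pentan-3-one | CCC(=O)CC | starting material
2 | (Z)-trimethyl(pent-2-en-3-yloxy)silane | C/C=C(/CC)O[Si](C)(C)C | intermediate
3 | malonyl dichloride | ClC(=O)CC(=O)Cl | starting material
4 | 6-ethyl-4-hydroxy-5-methyl-2H-pyran-2-one | CCc1oc(=O)cc(O)c1C | intermediate
5 | tert-butyl acrylate | C=CC(=O)OC(C)(C)C | starting material
6 | tert-butyl 3-(6-ethyl-4-hydroxy-5-methyl-2-oxo-2H-pyran-3-yl)propanoate | CCc1oc(=O)c(CCC(=O)OC(C)(C)C)c(O)c1C | intermediate
7 | tert-butyl 3-[4-(benzyloxy)-6-ethyl-5-methyl-2-oxo-2H-pyran-3-yl]propanoate | CCc1oc(=O)c(CCC(=O)OC(C)(C)C)c(OCc2ccccc2)c1C | intermediate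
8 | 3-[4-(benzyloxy)-6-ethyl-5-methyl-2-oxo-2H-pyran-3-yl]propanoic acid | CCc1oc(=O)c(CCC(=O)O)c(OCc2ccccc2)c1C | intermediate
9 | ethoxyacetylene | CCOC#C | starting material
10 | 3-[4-(benzyloxy)-6-ethyl-5-methyl-2-oxo-2H-pyran-3-yl]propanoyl chloride | CCc1oc(=O)c(CCC(Cl)=O)c(OCc2ccccc2)c1C | intermediate
11 | 4-(benzyloxy)-6-ethyl-5-methyl-3-(3-oxoprop-2-en-1-yl)-2H-pyran-2-one (ketene) | CCc1oc(=O)c(CC=C=O)c(OCc2ccccc2)c1C | intermediate
12 | 4-{[4-(benzyloxy)-6-ethyl-5-methyl-2-oxo-2H-pyran-3-yl]methyl}-3-ethoxycyclobut-2-en-1-one (racemic) | CCOC1=CC(=O)C1Cc1c(OCc2ccccc2)c(C)c(CC)oc1=O | intermediate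
13 | ethyl 4-methylpent-3-enoate | CCOC(=O)CC=C(C)C | starting material
14 | dibromomethane | BrCBr | starting material
15 | lithium 5-methylhex-4-en-1-yn-1-olate | [Li+].[O-]C#CCC=C(C)C | intermediate
16 | triisopropyl[(5-methylhex-4-en-1-yn-1-yl)oxy]silane | CC(C)=CCC#CO[Si](C(C)C)(C(C)C)C(C)C | intermediate
17 | 4-(benzyloxy)-3-[(2Z)-3-ethoxy-5-oxopenta-2,4-dien-1-yl]-6-ethyl-5-methyl-2H-pyran-2-one (vinylketene) | O=C=C/C(OCC)=C/Cc1c(OCc2ccccc2)c(C)c(CC)oc1=O | intermediate
18 | 4-{(1Z)-3-[4-(benzyloxy)-6-ethyl-5-methyl-2-oxo-2H-pyran-3-yl]-1-ethoxyprop-1-en-1-yl}-2-(3-methylbut-2-en-1-yl)-3-[(triisopropylsilyl)oxy]cyclobut-2-en-1-one (racemic) | O=C1C(CC=C(C)C)=C(O[Si](C(C)C)(C(C)C)C(C)C)C1/C(OCC)=C/Cc1c(OCc2ccccc2)c(C)c(CC)oc1=O | intermediate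
19 | 4-(benzyloxy)-3-{(2Z,4E)-3-ethoxy-6-(3-methylbut-2-en-1-yl)-7-oxo-5-[(triisopropylsilyl)oxy]hepta-2,4,6-trien-1-yl}-6-ethyl-5-methyl-2H-pyran-2-one (dienylketene) | O=C=C(CC=C(C)C)/C(O[Si](C(C)C)(C(C)C)C(C)C)=C\C(OCC)=C\Cc1c(OCc2ccccc2)c(C)c(CC)oc1=O | intermediate
20 | 6-{[4-(benzyloxy)-6-ethyl-5-methyl-2-oxo-2H-pyran-3-yl]methyl}-5-ethoxy-2-(3-methylbut-2-en-1-yl)-3-[(triisopropylsilyl)oxy]cyclohexa-2,4-dien-1-one (racemic) | O=C1C(CC=C(C)C)=C(O[Si](C(C)C)(C(C)C)C(C)C)C=C(OCC)C1Cc1c(OCc2ccccc2)c(C)c(CC)oc1=O | intermediate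
21 | 4-(benzyloxy)-3-{6-ethoxy-2-hydroxy-3-(3-methylbut-2-en-1-yl)-4-[(triisopropylsilyl)oxy]benzyl}-6-ethyl-5-methyl-2H-pyran-2-one | CCc1oc(=O)c(Cc2c(O)c(CC=C(C)C)c(O[Si](C(C)C)(C(C)C)C(C)C)cc2OCC)c(OCc2ccccc2)c1C | intermediate
22 | 4-(benzyloxy)-3-({7-ethoxy-2,2-dimethyl-5-[(triisopropylsilyl)oxy]-2H-chromen-8-yl}methyl)-6-ethyl-5-methyl-2H-pyran-2-one | CCc1oc(=O)c(Cc2c(OCC)cc(O[Si](C(C)C)(C(C)C)C(C)C)c3c2OC(C)(C)C=C3)c(OCc2ccccc2)c1C | intermediate
23 | 4-(benzyloxy)-3-[(7-ethoxy-5-hydroxy-2,2-dimethyl-2H-chromen-8-yl)methyl]-6-ethyl-5-methyl-2H-pyran-2-one | CCc1oc(=O)c(Cc2c(OCC)cc(O)c3c2OC(C)(C)C=C3)c(OCc2ccccc2)c1C | intermediate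
24 | 2-methylpropanoyl chloride | CC(C)C(=O)Cl | starting material
25 | 4-(benzyloxy)-3-{[7-ethoxy-5-hydroxy-2,2-dimethyl-6-(2-methylpropanoyl)-2H-chromen-8-yl]methyl}-6-ethyl-5-methyl-2H-pyran-2-one | CCc1oc(=O)c(Cc2c(OCC)c(C(=O)C(C)C)c(O)c3c2OC(C)(C)C=C3)c(OCc2ccccc2)c1C | intermediate
26 | 3-{[5,7-dihydroxy-2,2-dimethyl-6-(2-methylpropanoyl)-2H-chromen-8-yl]methyl}-6-ethyl-4-hydroxy-5-methyl-2H-pyran-2-one | CCc1oc(=O)c(Cc2c(O)c(C(=O)C(C)C)c(O)c3c2OC(C)(C)C=C3)c(O)c1C | target

**Step count**

Total: 12 steps. Longest linear sequence: 11 steps (steps 1–6 and 8–12, from pentan-3-one); the siloxyalkyne branch is one step (step 7).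

**Steps most likely to fail**

Step 8 (proposed new method). The ethoxy-bearing vinylketene may be used up by dimerisation or by acylating the phenol as it forms, or ring opening may lag behind thermal decomposition of the vinylogous ester. The fallback abandons the benzannulation for the established methylene-bridge assembly; it sets out from pyrone 4 and comes back to the route at target 26. Phloroglucinol is C-acylated with 24 (AlCl3, nitrobenzene/CH2Cl2) to 2-methyl-1-(2,4,6-trihydroxyphenyl)propan-1-one F1. Condensation of F1 with 3-methylbut-2-enal (ethylenediammonium diacetate, toluene, heat; Knoevenagel condensation then oxa-6π electrocyclisation) gives, after separation from the 8-acyl isomer, 1-(5,7-dihydroxy-2,2-dimethyl-2H-chromen-6-yl)-2-methylpropan-1-one F2. Pyrone 4 and N,N-dimethylmethyleneiminium iodide give the Mannich base 3-[(dimethylamino)methyl]-6-ethyl-4-hydroxy-5-methyl-2H-pyran-2-one F3. Warming F3 with F2 in MeCN expels dimethylamine to a 3-methylenepyran-2,4-dione, which alkylates the free C8 of F2 and gives 26 directly.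

Step 12. Dealkylation at the hindered C7 ether has no chelation assistance and may be slow, and longer exposure risks hydrohalogenation or ring opening of the chromene. The fallback turns the cleavage into a chelation-assisted one by masking the C5 hydroxyl; it sets out from 25 and comes back at 26. Acetylation of 25 (Ac2O, DMAP, Et3N, CH2Cl2) gives 8-{[4-(benzyloxy)-6-ethyl-5-methyl-2-oxo-2H-pyran-3-yl]methyl}-7-ethoxy-2,2-dimethyl-6-(2-methylpropanoyl)-2H-chromen-5-yl acetate F7. With the C5 oxygen blocked, BCl3 (CH2Cl2, −78 to −20 °C) can bind the ketone and the C7 ethoxy oxygen as a six-membered chelate and should remove the ethyl group quickly, together with the benzyl group, to give 8-[(6-ethyl-4-hydroxy-5-methyl-2-oxo-2H-pyran-3-yl)methyl]-7-hydroxy-2,2-dimethyl-6-(2-methylpropanoyl)-2H-chromen-5-yl acetate F8. Methanolysis of F8 (K2CO3, MeOH, 0 °C) removes the acetate and gives 26.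

Step 11. The Lewis acid may oligomerise the electron-rich chromene, the acylium ion may attack the C3=C4 double bond, and the pyrone benzyl group may be lost early. The fallback carries the pyran ring through the acylation in its saturated form; it sets out from 21 and comes back at 25. Acid-catalysed hydroalkoxylation of 21 (Amberlyst 15, toluene, rt) closes the prenyl group onto the C8a hydroxyl to give 4-(benzyloxy)-3-({7-ethoxy-2,2-dimethyl-5-[(triisopropylsilyl)oxy]-3,4-dihydro-2H-chromen-8-yl}methyl)-6-ethyl-5-methyl-2H-pyran-2-one F4. Desilylation of F4 (TBAF, AcOH, THF) gives 4-(benzyloxy)-3-[(7-ethoxy-5-hydroxy-2,2-dimethyl-3,4-dihydro-2H-chromen-8-yl)methyl]-6-ethyl-5-methyl-2H-pyran-2-one F5. Friedel–Crafts acylation of F5 with 24 (TiCl4, CH2Cl2), which the chroman tolerates, gives 4-(benzyloxy)-3-{[7-ethoxy-5-hydroxy-2,2-dimethyl-6-(2-methylpropanoyl)-3,4-dihydro-2H-chromen-8-yl]methyl}-6-ethyl-5-methyl-2H-pyran-2-one F6. Dehydrogenation of F6 with DDQ (dioxane, reflux) introduces the C3=C4 double bond and gives 25.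

**Further compounds**

F1 | step 8 | 2-methyl-1-(2,4,6-trihydroxyphenyl)propan-1-one | CC(C)C(=O)c1c(O)cc(O)cc1O
F2 | step 8 | 1-(5,7-dihydroxy-2,2-dimethyl-2H-chromen-6-yl)-2-methylpropan-1-one | CC(C)C(=O)c1c(O)cc2OC(C)(C)C=Cc2c1O
F3 | step 8 | 3-[(dimethylamino)methyl]-6-ethyl-4-hydroxy-5-methyl-2H-pyran-2-one | CCc1oc(=O)c(CN(C)C)c(O)c1C
F4 | step 11 | 4-(benzyloxy)-3-({7-ethoxy-2,2-dimethyl-5-[(triisopropylsilyl)oxy]-3,4-dihydro-2H-chromen-8-yl}methyl)-6-ethyl-5-methyl-2H-pyran-2-one | CCc1oc(=O)c(Cc2c(OCC)cc(O[Si](C(C)C)(C(C)C)C(C)C)c3c2OC(C)(C)CC3)c(OCc2ccccc2)c1C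
F5 | step 11 | 4-(benzyloxy)-3-[(7-ethoxy-5-hydroxy-2,2-dimethyl-3,4-dihydro-2H-chromen-8-yl)methyl]-6-ethyl-5-methyl-2H-pyran-2-one | CCc1oc(=O)c(Cc2c(OCC)cc(O)c3c2OC(C)(C)CC3)c(OCc2ccccc2)c1C
F6 | step 11 | 4-(benzyloxy)-3-{[7-ethoxy-5-hydroxy-2,2-dimethyl-6-(2-methylpropanoyl)-3,4-dihydro-2H-chromen-8-yl]methyl}-6-ethyl-5-methyl-2H-pyran-2-one | CCc1oc(=O)c(Cc2c(OCC)c(C(=O)C(C)C)c(O)c3c2OC(C)(C)CC3)c(OCc2ccccc2)c1C
F7 | step 12 | 8-{[4-(benzyloxy)-6-ethyl-5-methyl-2-oxo-2H-pyran-3-yl]methyl}-7-ethoxy-2,2-dimethyl-6-(2-methylpropanoyl)-2H-chromen-5-yl acetate | CCc1oc(=O)c(Cc2c(OCC)c(C(=O)C(C)C)c(OC(C)=O)c3c2OC(C)(C)C=C3)c(OCc2ccccc2)c1C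
F8 | step 12 | 8-[(6-ethyl-4-hydroxy-5-methyl-2-oxo-2H-pyran-3-yl)methyl]-7-hydroxy-2,2-dimethyl-6-(2-methylpropanoyl)-2H-chromen-5-yl acetate | CCc1oc(=O)c(Cc2c(O)c(C(=O)C(C)C)c(OC(C)=O)c3c2OC(C)(C)C=C3)c(O)c1C
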